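## The problem

Target 19 is an achiral 2-arylbenzofuran. Ring A (C3a to C7a) is a phloroglucinol ring whose three oxygens are O1, the C4 hydroxyl and the C6 hydroxyl. The furan is closed through C2 and C3, and ring B (C1' to C6') is a resorcinol bonded through C1' to C2. There is no stereocentre, so nothing has to be set or relayed; the whole difficulty is regiochemistry and functional-group tolerance.

- On ring A the 1,1-dimethylallyl group must sit at C7, between O1 and the C6 oxygen, and not at the equally activated C5.
- On ring B both prenyl groups sit at C2' and C6', beside the biaryl bond, while C4' between the two oxygens stays free. Electrophilic prenylation or ortho-lithiation of a resorcinol gives the opposite pattern.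
- The C1'-C2 bond joins a doubly flanked aryl carbon to a furan carbon.
- The molecule has four free phenols on electron-rich rings and three allylic side chains, each ortho to a phenol. Acid closes these to chromans or dihydrofurans, so strong Lewis acids, hydrogenolysis and hot protic acid are excluded late in the route.
- The feature that opens the key step is the local mirror plane of ring B through C1' and C4'. Carbon chains at both C2' and C6' flank the C1'-C2 bond, which is the pattern an ortho,ortho'-dialkylation with ipso coupling writes onto an aryl iodide with two equivalent ortho C-H bonds.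

## Retrosynthesis

**19 from 18.** The last cut removes four O-CH2 acetal bonds, giving tetrakis(methoxymethyl) ether 18. Methyl ethers would need a boron trihalide and benzyl ethers hydrogenolysis, both fatal to the olefins. Aryl silyl ethers would not survive hot carbonate in the key step. The forward step asks that mild acid cleave four acetals faster than it protonates a trisubstituted olefin next to a phenol.

**18 from 15 via 17 and 16.** The two trisubstituted C=C bonds of the prenyl groups are cut to give dialdehyde 17, which comes from diol 16 and bis-silyl ether 15. A prenyl halide cannot be the alkylating partner of the key step, because it ionises on zerovalent palladium instead of adding to a palladacycle as a primary sp3 halide does. Each prenyl group therefore enters as a two-carbon oxygenated arm. The price is three finishing steps and a twofold Wittig reaction on enolisable arylacetaldehydes.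

**15 from 13, 14 and 10.** Three bonds are cut at once: C2'-CH2, C6'-CH2 and C1'-C2. This leads to symmetric iodide 13, two molecules of iodide 14 and boronate 10. A plain Suzuki cut of C1'-C2 alone would presuppose a ring B already alkylated at both positions next to the halide, and resorcinol chemistry does not provide that pattern. A double Claisen route from a resorcinol bis-allyl ether would scatter between C2'/C6' and C4'. The Catellani cut reduces ring B to an iodide with no carbon substituent. The forward reaction must complete both alkylations before ipso coupling and must prefer Suzuki capture to Heck addition.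

**10 from 6 via 8 and 7.** The C2-B bond goes back to the C2-Br bond of 8, the O1-C2 bond to gem-dibromo-olefin 7, and the C2=C3 bond to the formyl group of salicylaldehyde 6. Direct metalation of a C2-unsubstituted benzofuran is the neighbouring option. It would compete with the C5-H between two acetal oxygens, the best directed-metalation site in the molecule. A bromine placed by the ring closure removes that question.

**6 from 1 and 2 via 5 and 3.** The two acetal bonds of 6 are cut to triol 5. The C7-quaternary carbon bond is cut by a [3,3] shift to prenyl ether 3, which comes from aldehyde 1 and bromide 2. The choice of the ether oxygen is the critical point.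

- If the ether sat on the oxygen ortho to the formyl group (the later O1), the para carbon (the later C5) would be open. Crowded ortho-dienones from prenyl ethers readily undergo a second Cope shift there, which would give the linear prenyl isomer.
- With the ether on the oxygen para to the formyl group, the para carbon is blocked and the two ortho carbons are equivalent by symmetry. Only one reverse-prenyl product can form.
- The cost is that the two ortho hydroxyls of 5 must then be told apart. Step 3 relies on the shielding of the hydroxyl wedged between the quaternary carbon and the formyl group.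

**13 from 11 via 12; 14.** Iodide 13 comes from diol 12 by acetal formation and 12 from dimethyl ether 11 by ether cleavage. Both are protecting-group exchanges on a symmetric arene. Iodide 14 is bought.

## Roads not taken

**Alternative 1:** This road cuts O1-C7a. Ketone A2, a 2-(2-bromoaryl)-1-arylethanone, would cyclise through its enolate under CuI, a diamine and K3PO4 to give benzofuran A1.

- Merits: the ring closure is a single intramolecular copper coupling with no multicomponent timing problem, and it needs no base-sensitive heteroaryl boronate. In these respects it is the safer key step.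
- Weak points: A2 already contains ring B with both prenyl groups and a carbonyl carbon wedged between them. The hard substitution pattern is assumed, not made, and the aryl ketone is strongly hindered. A1 also lacks the 1,1-dimethylallyl group, which would have to come from a late Claisen shift of the 6-O-prenyl ether. In that unsymmetrical benzofuran C7 and C5 are both open ortho positions, and the heating would be done on a molecule carrying two more prenyl chains.
- Comparison: the chosen plan sets against the safer ring closure a symmetric, para-blocked Claisen step early on and the construction of the ring B pattern in the same operation as the biaryl bond.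

**Alternative 2:** This road cuts C4-C5 and grows ring A on a preformed furan. In keto ester A4 a base would form the terminal enolate of the methyl ketone, which acylates on the furan-3-carboxylate. Enolisation then gives A3, the target with ring B as its bis-acetal.

- Merits: the ring A oxygens arise from carbonyl groups, so ring A needs no phenol protection. The quaternary side chain is placed on sp3 carbon without any Claisen regiochemistry, and aromatisation drives the closure. In these respects it is better than the chosen plan.
- Weak points: the methine between the furan and the ketone is more acidic than the methyl group, so the productive enolate is the minor one. A4 is a fully substituted furan that needs a long linear build. It again contains the 2',6'-diprenylated ring B attached to a heteroaryl carbon, so the central problem is untouched. A3 must still lose two acetals in acid with three allylic chains present.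
- Comparison: the chosen plan is convergent and solves the ring B pattern, at the price of the protecting-group work on ring A.

**Alternative 3:** This road cuts C2-C3. The α-aryloxy arylacetic acid A6, activated as a mixed anhydride with Ac2O and NaOAc, would add through its enolate carbon to the ortho formyl group and lose CO2 and water. The product A5 is the same compound as 18.

- Merits: A6 is the O-alkylation product of aldehyde 6 of the present route. A5 would therefore lie two operations beyond 6 instead of seven, a clear advantage in step count.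
- Weak points: the O-alkylation joins a phenol flanked by a quaternary carbon and a hydrogen-bonded formyl group to a secondary benzylic carbon whose aryl ring has two ortho chains, a substitution at a doubly hindered centre. The arylacetic acid half needs the unsolved ring B pattern once more. Hot anhydride and acetate threaten the acetals.
- Comparison: the chosen plan avoids any substitution at hindered sp3 carbon and makes the ring B pattern itself, and accepts the longer sequence.

Key step: step 9

Remark: silyl ether 14 is taken as a catalogue reagent, and the 1,1-dimethylallyl group is named 2-methylbut-3-en-2-yl throughout.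

## Route

Step 1
Reactants: 1 2,4,6-trihydroxybenzaldehyde; 2 1-bromo-3-methylbut-2-ene (prenyl bromide)
Product: 3 2,6-dihydroxy-4-[(3-methylbut-2-en-1-yl)oxy]benzaldehyde
Conditions: 2 (1.0 equiv), K2CO3 (1.0 equiv), acetone, 0 °C to rt
Reagents that add atoms: none
Why: Williamson etherification; the 4-OH is para to the formyl group, the most acidic and the only one outside the hydrogen-bonded chelate, so one equivalent of weak base in an aprotic medium should alkylate it on oxygen before the chelated hydroxyls or ring carbon react.

Step 2
Reactants: 3 2,6-dihydroxy-4-[(3-methylbut-2-en-1-yl)oxy]benzaldehyde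
Product: 5 2,4,6-trihydroxy-3-(2-methylbut-3-en-2-yl)benzaldehyde, via ortho-dienone 4 (not isolated)
Conditions: PhNEt2, 185 °C, sealed tube, argon
Reagents that add atoms: none
Why: Aromatic Claisen rearrangement; the two ortho carbons are equivalent by symmetry and the para carbon carries the formyl group, so a Cope shift from dienone 4 is a reversible dead end and enolisation to the reverse-prenyl phenol is the only productive outlet, while the tertiary amine solvent speeds that enolisation and keeps the medium non-acidic.

Step 3
Reactants: 5 2,4,6-trihydroxy-3-(2-methylbut-3-en-2-yl)benzaldehyde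
Product: 6 2-hydroxy-4,6-bis(methoxymethoxy)-3-(2-methylbut-3-en-2-yl)benzaldehyde
Conditions: MOMCl (2.1 equiv), i-Pr2NEt (3 equiv), CH2Cl2, 0 °C
Reagents that add atoms: chloromethyl methyl ether, COCCl
Why: Selective O-alkylation to methoxymethyl ethers; the 4-OH (para to formyl, unchelated) and the 6-OH (one free flank) should react, whereas the 2-OH lies between the quaternary carbon and the formyl group and is forced into the hydrogen bond with the carbonyl, so it is the slowest.

Step 4
Reactants: 6 2-hydroxy-4,6-bis(methoxymethoxy)-3-(2-methylbut-3-en-2-yl)benzaldehyde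
Product: 7 2-(2,2-dibromoethenyl)-3,5-bis(methoxymethoxy)-6-(2-methylbut-3-en-2-yl)phenol
Conditions: CBr4 (2 equiv), PPh3 (2 equiv), Zn dust (2 equiv), CH2Cl2, rt, then 6, 0 °C to rt
Reagents that add atoms: carbon tetrabromide, BrC(Br)(Br)Br
Why: Ramirez gem-dibromo-olefination (first stage of the Corey-Fuchs sequence) applied to a salicylaldehyde; the zinc variant forms the ylide without a bromophosphonium by-product, so the acetals and the free hindered phenol should pass.

Step 5
Reactants: 7 2-(2,2-dibromoethenyl)-3,5-bis(methoxymethoxy)-6-(2-methylbut-3-en-2-yl)phenol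
Product: 8 2-bromo-4,6-bis(methoxymethoxy)-7-(2-methylbut-3-en-2-yl)-1-benzofuran
Conditions: CuI (5 mol%), K3PO4 (2 equiv), THF, 80 °C
Reagents that add atoms: none
Why: Copper-catalysed intramolecular Ullmann-type C-O coupling of the phenoxide with the cis C-Br bond of the gem-dibromo-olefin closes the five-membered ring and leaves the second bromine at C2.

Step 6
Reactants: 8 2-bromo-4,6-bis(methoxymethoxy)-7-(2-methylbut-3-en-2-yl)-1-benzofuran
Product: 10 2-[4,6-bis(methoxymethoxy)-7-(2-methylbut-3-en-2-yl)-1-benzofuran-2-yl]-4,4,5,5-tetramethyl-1,3,2-dioxaborolane, via 2-lithiobenzofuran 9 (not isolated)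
Conditions: n-BuLi (1.05 equiv), THF, -78 °C; i-PrOBpin (1.3 equiv), -78 °C to rt; H2O
Reagents that add atoms: 2-isopropoxy-4,4,5,5-tetramethyl-1,3,2-dioxaborolane, CC(C)OB1OC(C)(C)C(C)(C)O1
Why: Bromine-lithium exchange followed by borylation; exchange at -78 °C is much faster than deprotonation at C5 between the two acetal oxygens, so the bromine fixes boron at C2, and the borate collapses to the pinacol ester on warming.

Step 7
Reactants: 11 1-iodo-3,5-dimethoxybenzene
Product: 12 5-iodobenzene-1,3-diol
Conditions: BBr3 (3 equiv), CH2Cl2, -78 °C to rt; H2O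
Reagents that add atoms: none
Why: Lewis-acid cleavage of aryl methyl ethers with BBr3; the aryl iodide is inert to the reagent and no acid-sensitive group is present yet.

Step 8
Reactants: 12 5-iodobenzene-1,3-diol
Product: 13 1-iodo-3,5-bis(methoxymethoxy)benzene
Conditions: MOMCl (2.5 equiv), i-Pr2NEt (3 equiv), CH2Cl2, 0 °C to rt
Reagents that add atoms: chloromethyl methyl ether, COCCl
Why: Methoxymethyl ether formation on two unhindered phenols; the acetals are small, base-stable neighbours for the coming C-H palladation.

Step 9
Reactants: 13 1-iodo-3,5-bis(methoxymethoxy)benzene; 14 tert-butyl(2-iodoethoxy)dimethylsilane; 10 2-[4,6-bis(methoxymethoxy)-7-(2-methylbut-3-en-2-yl)-1-benzofuran-2-yl]-4,4,5,5-tetramethyl-1,3,2-dioxaborolane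
Product: 15 2-{2,6-bis[2-(tert-butyldimethylsilyloxy)ethyl]-3,5-bis(methoxymethoxy)phenyl}-4,6-bis(methoxymethoxy)-7-(2-methylbut-3-en-2-yl)-1-benzofuran
Conditions: Pd(OAc)2 (10 mol%), P(2-furyl)3 (20 mol%), norbornene (2 equiv), Cs2CO3 (5 equiv), 14 (5 equiv), 10 (1.3 equiv, added over several hours), DMF, 70 °C
Reagents that add atoms: none
Why: Zerovalent palladium inserts into the C1'-I bond of 13, norbornene carbopalladates, and C-H palladation at C2' gives a five-membered palladacycle of divalent palladium. The palladacycle adds iodide 14 in an SN2-type oxidative addition to tetravalent palladium, reductive elimination forms the C2'-CH2 bond, and the sequence repeats at the equivalent C6'. With both ortho sites filled, norbornene is expelled by β-carbon elimination, and the crowded arylpalladium is captured by boronate 10 through transmetalation and reductive elimination, which makes the C1'-C2 bond last. The closest known reaction is the Catellani ortho,ortho'-dialkylation of aryl iodides with primary alkyl halides terminated by Suzuki coupling to 2,6-dialkylbiaryls. No ring is closed and no stereocentre is formed. The step needs two alkylations before ipso coupling; the mirror symmetry of 13, the small alkoxy neighbours, the large excess of 14 and the slow addition of 10 should secure this. It also needs Suzuki capture to outrun Heck addition to the vinyl group of 10; that olefin hangs on a quaternary carbon, and norbornene is the better, reversibly bound olefin partner.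

Step 10
Reactants: 15 2-{2,6-bis[2-(tert-butyldimethylsilyloxy)ethyl]-3,5-bis(methoxymethoxy)phenyl}-4,6-bis(methoxymethoxy)-7-(2-methylbut-3-en-2-yl)-1-benzofuran
Product: 16 2,2'-{2-[4,6-bis(methoxymethoxy)-7-(2-methylbut-3-en-2-yl)-1-benzofuran-2-yl]-4,6-bis(methoxymethoxy)-1,3-phenylene}di(ethan-1-ol)
Conditions: TBAF (2.5 equiv), THF, 0 °C to rt; H2O
Reagents that add atoms: none
Why: Fluoride-mediated desilylation of two primary silyl ethers; acetals, olefins and the benzofuran are inert to fluoride.

Step 11
Reactants: 16 2,2'-{2-[4,6-bis(methoxymethoxy)-7-(2-methylbut-3-en-2-yl)-1-benzofuran-2-yl]-4,6-bis(methoxymethoxy)-1,3-phenylene}di(ethan-1-ol)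
Product: 17 2,2'-{2-[4,6-bis(methoxymethoxy)-7-(2-methylbut-3-en-2-yl)-1-benzofuran-2-yl]-4,6-bis(methoxymethoxy)-1,3-phenylene}diacetaldehyde
Conditions: Dess-Martin periodinane (2.6 equiv), CH2Cl2, 0 °C to rt; Na2S2O3/NaHCO3 work-up; used at once
Reagents that add atoms: none
Why: Dess-Martin oxidation of primary alcohols stops at the aldehyde under near-neutral conditions, which suits the enolisable arylacetaldehydes and the electron-rich rings.

Step 12
Reactants: 17 2,2'-{2-[4,6-bis(methoxymethoxy)-7-(2-methylbut-3-en-2-yl)-1-benzofuran-2-yl]-4,6-bis(methoxymethoxy)-1,3-phenylene}diacetaldehyde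
Product: 18 2-[3,5-bis(methoxymethoxy)-2,6-bis(3-methylbut-2-en-1-yl)phenyl]-4,6-bis(methoxymethoxy)-7-(2-methylbut-3-en-2-yl)-1-benzofuran
Conditions: i-PrPPh3I (3.5 equiv), n-BuLi (3.4 equiv), THF, 0 °C; then 17, -78 °C to rt
Reagents that add atoms: isopropyltriphenylphosphonium iodide, CC(C)[P+](c1ccccc1)(c1ccccc1)c1ccccc1.[I-]
Why: Twofold Wittig olefination with the unstabilised isopropylidene ylide turns each CH2-CHO arm into a prenyl group; no olefin geometry arises because the new carbon carries two methyl groups, and addition at low temperature should favour carbonyl addition over enolisation.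

Step 13
Reactants: 18 2-[3,5-bis(methoxymethoxy)-2,6-bis(3-methylbut-2-en-1-yl)phenyl]-4,6-bis(methoxymethoxy)-7-(2-methylbut-3-en-2-yl)-1-benzofuran
Product: 19 2-[3,5-dihydroxy-2,6-bis(3-methylbut-2-en-1-yl)phenyl]-7-(2-methylbut-3-en-2-yl)-1-benzofuran-4,6-diol
Conditions: HCl (1 M in MeOH), 30 °C, argon
Reagents that add atoms: none
Why: Acid-catalysed transacetalisation of aryl methoxymethyl ethers to methanol; protonation of the acetal oxygen is faster than protonation of the trisubstituted olefins at this acidity and temperature, the usual basis for unmasking prenylated phenols.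

## Compound list

1 | 2,4,6-trihydroxybenzaldehyde | O=Cc1c(O)cc(O)cc1O | starting material
2 | 1-bromo-3-methylbut-2-ene (prenyl bromide) | CC(C)=CCBr | starting material
3 | 2,6-dihydroxy-4-[(3-methylbut-2-en-1-yl)oxy]benzaldehyde | O=Cc1c(O)cc(OCC=C(C)C)cc1O | intermediate
4 | 2,6-dihydroxy-3-(2-methylbut-3-en-2-yl)-4-oxocyclohexa-1,5-diene-1-carbaldehyde (racemic, formed in situ) | O=CC1=C(O)C(C(C)(C)C=C)C(=O)C=C1O | intermediate
5 | 2,4,6-trihydroxy-3-(2-methylbut-3-en-2-yl)benzaldehyde | O=Cc1c(O)cc(O)c(C(C)(C)C=C)c1O | intermediate
6 | 2-hydroxy-4,6-bis(methoxymethoxy)-3-(2-methylbut-3-en-2-yl)benzaldehyde | O=Cc1c(O)c(C(C)(C)C=C)c(OCOC)cc1OCOC | intermediate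
7 | 2-(2,2-dibromoethenyl)-3,5-bis(methoxymethoxy)-6-(2-methylbut-3-en-2-yl)phenol | BrC(Br)=Cc1c(O)c(C(C)(C)C=C)c(OCOC)cc1OCOC | intermediate
8 | 2-bromo-4,6-bis(methoxymethoxy)-7-(2-methylbut-3-en-2-yl)-1-benzofuran | C=CC(C)(C)c1c(OCOC)cc(OCOC)c2cc(Br)oc12 | intermediate
9 | [4,6-bis(methoxymethoxy)-7-(2-methylbut-3-en-2-yl)-1-benzofuran-2-yl]lithium (formed in situ) | [Li]c1cc2c(OCOC)cc(OCOC)c(C(C)(C)C=C)c2o1 | intermediate
10 | 2-[4,6-bis(methoxymethoxy)-7-(2-methylbut-3-en-2-yl)-1-benzofuran-2-yl]-4,4,5,5-tetramethyl-1,3,2-dioxaborolane | C=CC(C)(C)c1c(OCOC)cc(OCOC)c2cc(B3OC(C)(C)C(C)(C)O3)oc12 | intermediate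
11 | 1-iodo-3,5-dimethoxybenzene | COc1cc(I)cc(OC)c1 | starting material
12 | 5-iodobenzene-1,3-diol | Oc1cc(I)cc(O)c1 | intermediate
13 | 1-iodo-3,5-bis(methoxymethoxy)benzene | COCOc1cc(I)cc(OCOC)c1 | intermediate
14 | tert-butyl(2-iodoethoxy)dimethylsilane | ICCO[Si](C)(C)C(C)(C)C | starting material
15 | 2-{2,6-bis[2-(tert-butyldimethylsilyloxy)ethyl]-3,5-bis(methoxymethoxy)phenyl}-4,6-bis(methoxymethoxy)-7-(2-methylbut-3-en-2-yl)-1-benzofuran | C=CC(C)(C)c1c(OCOC)cc(OCOC)c2cc(-c3c(CCO[Si](C)(C)C(C)(C)C)c(OCOC)cc(OCOC)c3CCO[Si](C)(C)C(C)(C)C)oc12 | intermediate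
16 | 2,2'-{2-[4,6-bis(methoxymethoxy)-7-(2-methylbut-3-en-2-yl)-1-benzofuran-2-yl]-4,6-bis(methoxymethoxy)-1,3-phenylene}di(ethan-1-ol) | C=CC(C)(C)c1c(OCOC)cc(OCOC)c2cc(-c3c(CCO)c(OCOC)cc(OCOC)c3CCO)oc12 | intermediate
17 | 2,2'-{2-[4,6-bis(methoxymethoxy)-7-(2-methylbut-3-en-2-yl)-1-benzofuran-2-yl]-4,6-bis(methoxymethoxy)-1,3-phenylene}diacetaldehyde | C=CC(C)(C)c1c(OCOC)cc(OCOC)c2cc(-c3c(CC=O)c(OCOC)cc(OCOC)c3CC=O)oc12 | intermediate
18 | 2-[3,5-bis(methoxymethoxy)-2,6-bis(3-methylbut-2-en-1-yl)phenyl]-4,6-bis(methoxymethoxy)-7-(2-methylbut-3-en-2-yl)-1-benzofuran | C=CC(C)(C)c1c(OCOC)cc(OCOC)c2cc(-c3c(CC=C(C)C)c(OCOC)cc(OCOC)c3CC=C(C)C)oc12 | intermediate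
19 | 2-[3,5-dihydroxy-2,6-bis(3-methylbut-2-en-1-yl)phenyl]-7-(2-methylbut-3-en-2-yl)-1-benzofuran-4,6-diol | C=CC(C)(C)c1c(O)cc(O)c2cc(-c3c(CC=C(C)C)c(O)cc(O)c3CC=C(C)C)oc12 | target

## Step count and least certain steps

Total: 13 steps. Longest linear sequence: 11 steps (steps 1 to 6, then 9 to 13).

**Step 9 (key step).** The most likely failure is mistimed ipso capture. The boronate may transmetalate to the arylpalladium iodide before both alkyl groups are in place, and the 2-benzofuranyl boronate may be lost by protodeboronation in hot carbonate. Either process leaves under-alkylated biaryl or unused iodide.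

The fallback removes the boronate and closes the furan after the three-component step. It sets out from dibromo-olefin 7. Treatment with n-BuLi (3 equiv, THF, -78 °C) should give 2-ethynyl-3,5-bis(methoxymethoxy)-6-(2-methylbut-3-en-2-yl)phenol F1. Iodide 13 and iodide 14 are then combined with F1 under the same Pd(OAc)2 and norbornene conditions. A terminal alkyne is a known terminator of the ortho,ortho'-dialkylation, is not base-labile, and couples without copper more slowly than norbornene inserts. This should give 2-({2,6-bis[2-(tert-butyldimethylsilyloxy)ethyl]-3,5-bis(methoxymethoxy)phenyl}ethynyl)-3,5-bis(methoxymethoxy)-6-(2-methylbut-3-en-2-yl)phenol F2. Its 5-endo-dig hydroalkoxylation (Cs2CO3 in DMF or catalytic CuI, possibly in the same flask) returns to the route at 15.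

**Step 2.** The most likely failure is thermal over-reaction of the polyphenolic product. A hydroxyl next to the new side chain may add to its vinyl group, the formyl group may be expelled from the para-dienone, or the side chain may be lost, because the product carries two ortho hydroxyls and sits at 185 °C.

The fallback masks the two chelating hydroxyls during the rearrangement. It sets out from 3. NaH and chloromethyl methyl ether in DMF should give 2,6-bis(methoxymethoxy)-4-[(3-methylbut-2-en-1-yl)oxy]benzaldehyde F3. Heating in PhNEt2 gives 4-hydroxy-2,6-bis(methoxymethoxy)-3-(2-methylbut-3-en-2-yl)benzaldehyde F4, still as a single regioisomer by symmetry. Brief treatment with methanolic HCl returns to the route at 5.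

**Step 3.** The most likely failure is incomplete discrimination between the two hydroxyls ortho to the formyl group. The acetal may go onto the hindered 2-OH, or a third acetal may form, because the difference rests only on shielding and hydrogen bonding.

The fallback sets the difference before the rearrangement. It sets out from 3. One equivalent of chloromethyl methyl ether with i-Pr2NEt should give 2-hydroxy-6-(methoxymethoxy)-4-[(3-methylbut-2-en-1-yl)oxy]benzaldehyde F5, whose remaining hydroxyl is locked in the chelate. The Claisen shift then gives 2,4-dihydroxy-6-(methoxymethoxy)-3-(2-methylbut-3-en-2-yl)benzaldehyde F6. Here the regiochemistry rests on chelate-induced bond fixation, which directs migration to the carbon beside the chelated hydroxyl, and no longer on symmetry. Alkylation of the unchelated 4-OH with one more equivalent of chloromethyl methyl ether returns to the route at 6.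

**Step 12.** The most likely failure is enolisation of the arylacetaldehydes by the basic ylide. This leads to self-condensation or incomplete twofold olefination, because the α-protons are both benzylic and next to a carbonyl group.

The fallback reverses the polarity. It sets out from diol 16. Iodine, PPh3 and imidazole should give 2-[2,6-bis(2-iodoethyl)-3,5-bis(methoxymethoxy)phenyl]-4,6-bis(methoxymethoxy)-7-(2-methylbut-3-en-2-yl)-1-benzofuran F7. PPh3 in refluxing MeCN gives the bis(triphenylphosphonium) diiodide F8. Its bis-ylide, formed with KN(SiMe3)2, reacts with acetone and returns to the route at 18.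

**Step 13.** The most likely failure is acid-promoted ring closure of a freed phenol onto the neighbouring prenyl or dimethylallyl chain before all four acetals are gone. Every phenol has an ortho allylic chain, and the electron-rich rings make the tertiary cations easy to form.

The fallback exchanges the acetals for silyl ethers before the prenyl groups exist, so that the last step uses fluoride. It sets out from 15.

- Methanolic HCl removes the four acetals and both silyl groups and gives 2-[3,5-dihydroxy-2,6-bis(2-hydroxyethyl)phenyl]-7-(2-methylbut-3-en-2-yl)-1-benzofuran-4,6-diol F9.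
- TBSOTf and 2,6-lutidine give the hexakis(tert-butyldimethylsilyl) ether F10.
- Pyridinium p-toluenesulfonate in MeOH cleaves only the two primary silyl ethers and gives the tetrakis(aryl silyl ether) diol F11.
- Dess-Martin oxidation gives the tetrakis(aryl silyl ether) dialdehyde F12.
- The isopropylidene Wittig reaction gives the tetrakis(tert-butyldimethylsilyl) ether of the target F13.
- TBAF buffered with acetic acid returns to the route at 19.

## Further compounds

F1 | step 9 | 2-ethynyl-3,5-bis(methoxymethoxy)-6-(2-methylbut-3-en-2-yl)phenol | C#Cc1c(O)c(C(C)(C)C=C)c(OCOC)cc1OCOC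
F2 | step 9 | 2-({2,6-bis[2-(tert-butyldimethylsilyloxy)ethyl]-3,5-bis(methoxymethoxy)phenyl}ethynyl)-3,5-bis(methoxymethoxy)-6-(2-methylbut-3-en-2-yl)phenol | C=CC(C)(C)c1c(O)c(C#Cc2c(CCO[Si](C)(C)C(C)(C)C)c(OCOC)cc(OCOC)c2CCO[Si](C)(C)C(C)(C)C)c(OCOC)cc1OCOC
F3 | step 2 | 2,6-bis(methoxymethoxy)-4-[(3-methylbut-2-en-1-yl)oxy]benzaldehyde | O=Cc1c(OCOC)cc(OCC=C(C)C)cc1OCOC
F4 | step 2 | 4-hydroxy-2,6-bis(methoxymethoxy)-3-(2-methylbut-3-en-2-yl)benzaldehyde | O=Cc1c(OCOC)cc(O)c(C(C)(C)C=C)c1OCOC
F5 | step 3 | 2-hydroxy-6-(methoxymethoxy)-4-[(3-methylbut-2-en-1-yl)oxy]benzaldehyde | O=Cc1c(O)cc(OCC=C(C)C)cc1OCOC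
F6 | step 3 | 2,4-dihydroxy-6-(methoxymethoxy)-3-(2-methylbut-3-en-2-yl)benzaldehyde | O=Cc1c(O)c(C(C)(C)C=C)c(O)cc1OCOC
F7 | step 12 | 2-[2,6-bis(2-iodoethyl)-3,5-bis(methoxymethoxy)phenyl]-4,6-bis(methoxymethoxy)-7-(2-methylbut-3-en-2-yl)-1-benzofuran | C=CC(C)(C)c1c(OCOC)cc(OCOC)c2cc(-c3c(CCI)c(OCOC)cc(OCOC)c3CCI)oc12
F8 | step 12 | ({2-[4,6-bis(methoxymethoxy)-7-(2-methylbut-3-en-2-yl)-1-benzofuran-2-yl]-4,6-bis(methoxymethoxy)-1,3-phenylene}di(ethane-2,1-diyl))bis(triphenylphosphonium) diiodide | C=CC(C)(C)c1c(OCOC)cc(OCOC)c2cc(-c3c(CC[P+](c4ccccc4)(c4ccccc4)c4ccccc4)c(OCOC)cc(OCOC)c3CC[P+](c4ccccc4)(c4ccccc4)c4ccccc4)oc12.[I-].[I-]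
F9 | step 13 | 2-[3,5-dihydroxy-2,6-bis(2-hydroxyethyl)phenyl]-7-(2-methylbut-3-en-2-yl)-1-benzofuran-4,6-diol | C=CC(C)(C)c1c(O)cc(O)c2cc(-c3c(CCO)c(O)cc(O)c3CCO)oc12
F10 | step 13 | hexakis(tert-butyldimethylsilyl) ether of F9 | C=CC(C)(C)c1c(O[Si](C)(C)C(C)(C)C)cc(O[Si](C)(C)C(C)(C)C)c2cc(-c3c(CCO[Si](C)(C)C(C)(C)C)c(O[Si](C)(C)C(C)(C)C)cc(O[Si](C)(C)C(C)(C)C)c3CCO[Si](C)(C)C(C)(C)C)oc12
F11 | step 13 | 2,2'-{2-[4,6-bis(tert-butyldimethylsilyloxy)-7-(2-methylbut-3-en-2-yl)-1-benzofuran-2-yl]-4,6-bis(tert-butyldimethylsilyloxy)-1,3-phenylene}di(ethan-1-ol) | C=CC(C)(C)c1c(O[Si](C)(C)C(C)(C)C)cc(O[Si](C)(C)C(C)(C)C)c2cc(-c3c(CCO)c(O[Si](C)(C)C(C)(C)C)cc(O[Si](C)(C)C(C)(C)C)c3CCO)oc12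
F12 | step 13 | 2,2'-{2-[4,6-bis(tert-butyldimethylsilyloxy)-7-(2-methylbut-3-en-2-yl)-1-benzofuran-2-yl]-4,6-bis(tert-butyldimethylsilyloxy)-1,3-phenylene}diacetaldehyde | C=CC(C)(C)c1c(O[Si](C)(C)C(C)(C)C)cc(O[Si](C)(C)C(C)(C)C)c2cc(-c3c(CC=O)c(O[Si](C)(C)C(C)(C)C)cc(O[Si](C)(C)C(C)(C)C)c3CC=O)oc12
F13 | step 13 | 2-[3,5-bis(tert-butyldimethylsilyloxy)-2,6-bis(3-methylbut-2-en-1-yl)phenyl]-4,6-bis(tert-butyldimethylsilyloxy)-7-(2-methylbut-3-en-2-yl)-1-benzofuran | C=CC(C)(C)c1c(O[Si](C)(C)C(C)(C)C)cc(O[Si](C)(C)C(C)(C)C)c2cc(-c3c(CC=C(C)C)c(O[Si](C)(C)C(C)(C)C)cc(O[Si](C)(C)C(C)(C)C)c3CC=C(C)C)oc12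
A1 | alternative 1 | 2-[3,5-bis(methoxymethoxy)-2,6-bis(3-methylbut-2-en-1-yl)phenyl]-4-(methoxymethoxy)-6-[(3-methylbut-2-en-1-yl)oxy]-1-benzofuran | CC(C)=CCOc1cc(OCOC)c2cc(-c3c(CC=C(C)C)c(OCOC)cc(OCOC)c3CC=C(C)C)oc2c1
A2 | alternative 1 | 2-{2-bromo-6-(methoxymethoxy)-4-[(3-methylbut-2-en-1-yl)oxy]phenyl}-1-[3,5-bis(methoxymethoxy)-2,6-bis(3-methylbut-2-en-1-yl)phenyl]ethan-1-one | CC(C)=CCOc1cc(Br)c(CC(=O)c2c(CC=C(C)C)c(OCOC)cc(OCOC)c2CC=C(C)C)c(OCOC)c1
A3 | alternative 2 | 2-[3,5-bis(methoxymethoxy)-2,6-bis(3-methylbut-2-en-1-yl)phenyl]-7-(2-methylbut-3-en-2-yl)-1-benzofuran-4,6-diol | C=CC(C)(C)c1c(O)cc(O)c2cc(-c3c(CC=C(C)C)c(OCOC)cc(OCOC)c3CC=C(C)C)oc12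
A4 | alternative 2 | methyl 5-[3,5-bis(methoxymethoxy)-2,6-bis(3-methylbut-2-en-1-yl)phenyl]-2-(4,4-dimethyl-2-oxohex-5-en-3-yl)furan-3-carboxylate (racemic) | COC(=O)c1cc(-c2c(CC=C(C)C)c(OCOC)cc(OCOC)c2CC=C(C)C)oc1C(C(C)=O)C(C)(C)C=C
A5 | alternative 3 | 2-[3,5-bis(methoxymethoxy)-2,6-bis(3-methylbut-2-en-1-yl)phenyl]-4,6-bis(methoxymethoxy)-7-(2-methylbut-3-en-2-yl)-1-benzofuran (identical with 18) | C=CC(C)(C)c1c(OCOC)cc(OCOC)c2cc(-c3c(CC=C(C)C)c(OCOC)cc(OCOC)c3CC=C(C)C)oc12
A6 | alternative 3 | 2-[2-formyl-3,5-bis(methoxymethoxy)-6-(2-methylbut-3-en-2-yl)phenoxy]-2-[3,5-bis(methoxymethoxy)-2,6-bis(3-methylbut-2-en-1-yl)phenyl]acetic acid (racemic) | OC(=O)C(Oc1c(C=O)c(OCOC)cc(OCOC)c1C(C)(C)C=C)c1c(CC=C(C)C)c(OCOC)cc(OCOC)c1CC=C(C)C
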